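**Retrosynthetic overview**

1. The side chain is joined last: Grignard reagent 21 (C26, Z-olefin, three S methyl centres) adds to ring aldehyde 8; oxidation and methylenation then give the exocyclic C=CH2.
2. Chain: one iridium-catalysed hydrogenation of all-E geranylgeranylacetone sets the three methyl stereocentres with one catalyst; a Baeyer–Villiger trim gives the C21 bromide, and syn-carbocupration of propyne followed by oxirane opening builds the Z-trisubstituted olefin.
3. Ring numbering used below: C1 = CH bearing the side chain, C2 = CH2, C3 = CH=, C4 = C(CH3)=, C5 = allylic CH2, C6 = CH2. Enabling feature: C1 is a stereocentre only because its two CH2 arms C2 and C6 are told apart by the C3=C4 double bond; in a cyclobutanol (four-membered ring C1–C2–C3–C6, carbinol C3 carrying an isopropenyl group that supplies C4, its CH3 and C5) these two arms are enantiotopic.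
4. Key disconnection: bond C5–C6. A ligand-controlled rhodium ring expansion cuts C3–C6 and joins C6 to C5; this closes the six-membered ring, sets C1 and leaves a ketone at C3, from which the C3=C4 olefin is drawn (enol triflate, then reduction).
5. Ring order: the cyclobutane is bought (1) and serves as a temporary ring; the cyclohexene ring, the only ring of the target, is formed in step 2.

Key step: step 2

Assumption: geometrically pure (5E,9E,13E)-geranylgeranylacetone 9 is used (drug-grade material is a 5E/5Z mixture and would have to be separated), because olefin geometry decides the configuration set in step 7.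
Assumption: in the two ligand-controlled steps (2 and 7) the ligand enantiomer is the one that delivers the configuration drawn; the sense of induction on these substrates has to be established by correlation.

**Route**

Step 1
Reactants: 1 3-[(benzyloxy)methyl]cyclobutan-1-one; 2 isopropenylmagnesium bromide (prop-1-en-2-ylmagnesium bromide)
Product: 3 cis-3-[(benzyloxy)methyl]-1-(prop-1-en-2-yl)cyclobutan-1-ol (OH cis to CH2OBn; achiral)
Conditions: THF, −78 °C; aqueous work-up; chromatography to remove the minor trans isomer
Reagents that add atoms: none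
Why: Grignard 1,2-addition to the strained ketone, in which the nucleophile should enter the puckered ring on the face anti to the 3-substituent so that the hydroxyl ends up cis to CH2OBn.

Step 2
Reactants: 3 cis-3-[(benzyloxy)methyl]-1-(prop-1-en-2-yl)cyclobutan-1-ol
Product: 4 (5R)-5-[(benzyloxy)methyl]-2-methylcyclohexan-1-one (mixture of epimers at C2)
Conditions: [Rh(OH)(cod)]2 (2.5 mol %), (R)-DTBM-SEGPHOS (6 mol %), toluene, 80 °C, slow addition of 3
Reagents that add atoms: none
Why: Proposed new method: the rhodium alkoxide of 3 should undergo β-carbon elimination of one of the two enantiotopic ring bonds (C3–C6 or C3–C2, chosen by the chiral bisphosphine), giving a primary alkylrhodium at C6 held next to the isopropenyl ketone just unmasked; 1,4-addition of this alkyl group to the enone terminus C5 then forms the C5–C6 bond and a rhodium enolate, which is protonated by the next molecule of 3. The closest known reaction type is the enantioselective rhodium/bisphosphine ring expansion of prochiral 1-allenyl tert-cyclobutanols to cyclohexenones (β-carbon elimination, then intramolecular addition of the alkylrhodium to the unsaturated ketone), together with conjugate addition of such ring-opened alkylrhodium species to enones. The six-membered ring closes in a 6-endo-trig conjugate mode, since 5-exo attack at the α-carbon is electronically mismatched and would create a quaternary centre. The ring stereocentre (C5 of 4, the future C1) is set by the ligand-controlled choice between the enantiotopic C–C bonds, which is why a single (cis) diastereomer of 3 is used; the methyl-bearing carbon arises from unselective enolate protonation and does not matter because it becomes sp2 in step 3. Beyond this the step needs ring closure to outrun β-hydride elimination at the tertiary C–H next to the metal and protodemetalation; chelation of the enone to the four-coordinate alkylrhodium (no free cis site), an ether rather than a carbonyl substituent on that carbon, and aprotic conditions at low substrate concentration are meant to secure it.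

Step 3
Reactants: 4 (5R)-5-[(benzyloxy)methyl]-2-methylcyclohexan-1-one
Product: 5 (5R)-5-[(benzyloxy)methyl]-2-methylcyclohex-1-en-1-yl trifluoromethanesulfonate
Conditions: Tf2O, 2,6-di-tert-butyl-4-methylpyridine, CH2Cl2, 0 °C to rt
Reagents that add atoms: trifluoromethanesulfonic anhydride, O=S(=O)(OS(=O)(=O)C(F)(F)F)C(F)(F)F
Why: Enol triflate formation through the O-triflyl oxocarbenium ion, which should lose the proton from the more substituted α-carbon (thermodynamic, Zaitsev-type control) and so place the double bond between the carbonyl carbon and the methyl-bearing carbon without touching the ring stereocentre.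

Step 4
Reactants: 5 (5R)-5-[(benzyloxy)methyl]-2-methylcyclohex-1-en-1-yl trifluoromethanesulfonate
Product: 6 (R)-{[(4-methylcyclohex-3-en-1-yl)methoxy]methyl}benzene
Conditions: Pd(OAc)2 (5 mol %), PPh3 (10 mol %), HCO2H, Bu3N, DMF, 60 °C
Reagents that add atoms: none
Why: Palladium-catalysed formate reduction of an enol triflate (oxidative addition, decarboxylation of the formate, reductive elimination) replaces OTf by H with the double bond held in place, and the benzyl ether is inert to it.

Step 5
Reactants: 6 (R)-{[(4-methylcyclohex-3-en-1-yl)methoxy]methyl}benzene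
Product: 7 (R)-(4-methylcyclohex-3-en-1-yl)methanol
Conditions: Li, NH3(l), THF, −78 °C; NH4Cl
Reagents that add atoms: none
Why: Dissolving-metal (Birch-type) cleavage of the benzyl ether, chosen over hydrogenolysis because the isolated trisubstituted olefin is not reduced under these conditions.

Step 6
Reactants: 7 (R)-(4-methylcyclohex-3-en-1-yl)methanol
Product: 8 (R)-4-methylcyclohex-3-ene-1-carbaldehyde
Conditions: Dess–Martin periodinane, CH2Cl2, 0 °C; used directly (volatile)
Reagents that add atoms: none
Why: Dess–Martin oxidation stops at the aldehyde under non-enolising conditions, so the α-stereocentre should be kept.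

Step 7
Reactants: 9 (5E,9E,13E)-6,10,14,18-tetramethylnonadeca-5,9,13,17-tetraen-2-one (all-E geranylgeranylacetone)
Product: 10 (6S,10S,14S)-6,10,14,18-tetramethylnonadecan-2-one
Conditions: H2 (50 bar), [Ir(cod)(L*)][B(C6H3(CF3)2)4] (1 mol %; L* = chiral 2-aryl-8-(di-tert-butylphosphinooxy)-5,6,7,8-tetrahydroquinoline, enantiomer giving the all-S product), CH2Cl2, 25 °C
Reagents that add atoms: none
Why: Iridium P,N-ligand-catalysed asymmetric hydrogenation of unfunctionalised trisubstituted olefins, in which each E double bond is reduced with the same catalyst-controlled facial sense, so that C6, C10 and C14 should all be set S by one catalyst (the isopropylidene end gives no stereocentre).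

Step 8
Reactants: 10 (6S,10S,14S)-6,10,14,18-tetramethylnonadecan-2-one
Product: 12 (4S,8S,12S)-4,8,12,16-tetramethylheptadecan-1-ol, via acetate 11 (not isolated)
Conditions: mCPBA, CF3CO2H (cat.), CH2Cl2, rt; then K2CO3 (cat.), MeOH, rt
Reagents that add atoms: 3-chloroperoxybenzoic acid (mCPBA), OOC(=O)c1cccc(Cl)c1
Why: Baeyer–Villiger oxidation with migration of the primary alkyl group in preference to methyl gives the acetate, and methanolysis frees the C21 alcohol with the remote stereocentres untouched.

Step 9
Reactants: 12 (4S,8S,12S)-4,8,12,16-tetramethylheptadecan-1-ol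
Product: 13 (4S,8S,12S)-1-bromo-4,8,12,16-tetramethylheptadecane
Conditions: CBr4, PPh3, CH2Cl2, 0 °C
Reagents that add atoms: carbon tetrabromide, BrC(Br)(Br)Br
Why: Appel reaction (SN2 displacement at the primary carbinol carbon).

Step 10
Reactants: 13 (4S,8S,12S)-1-bromo-4,8,12,16-tetramethylheptadecane; 14 propyne; 15 oxirane
Product: 19 (3Z,8S,12S,16S)-4,8,12,16,20-pentamethylhenicos-3-en-1-ol, via Grignard reagent 16 (not isolated), via alkylcopper 17 (not isolated), via alkenylcopper 18 (not isolated)
Conditions: Mg, Et2O; CuBr·SMe2 (1 equiv), Et2O/Me2S, −45 °C; 14, −25 °C; LiC≡C-nPr, HMPA, then 15, −45 to 0 °C; H2O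
Reagents that add atoms: none
Why: Carbocupration of a terminal alkyne, in which the alkylcopper adds syn across propyne with the alkyl group on the internal carbon, and the alkenylcopper (activated as its alkynyl cuprate) opens oxirane with retention at the vinylic carbon, so that the long chain and the CH2CH2OH group end up cis (Z).

Step 11
Reactants: 19 (3Z,8S,12S,16S)-4,8,12,16,20-pentamethylhenicos-3-en-1-ol
Product: 20 (3Z,8S,12S,16S)-1-bromo-4,8,12,16,20-pentamethylhenicos-3-ene
Conditions: CBr4, PPh3, CH2Cl2, 0 °C
Reagents that add atoms: carbon tetrabromide, BrC(Br)(Br)Br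
Why: Appel reaction at the primary homoallylic alcohol, which leaves the olefin geometry untouched.

Step 12
Reactants: 20 (3Z,8S,12S,16S)-1-bromo-4,8,12,16,20-pentamethylhenicos-3-ene; 8 (R)-4-methylcyclohex-3-ene-1-carbaldehyde
Product: 22 (4Z,9S,13S,17S)-5,9,13,17,21-pentamethyl-1-[(1R)-4-methylcyclohex-3-en-1-yl]docos-4-en-1-ol (mixture of carbinol epimers), via Grignard reagent 21 (not isolated)
Conditions: Mg, THF, rt; then 8, THF, −78 to −20 °C; aqueous work-up
Reagents that add atoms: none
Why: Grignard addition to the aldehyde at low temperature, where 1,2-addition should outrun enolisation of the α-branched aldehyde; the new carbinol centre is formed without control, which does not matter because it is oxidised in step 13.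

Step 13
Reactants: 22 (4Z,9S,13S,17S)-5,9,13,17,21-pentamethyl-1-[(1R)-4-methylcyclohex-3-en-1-yl]docos-4-en-1-ol
Product: 23 (4Z,9S,13S,17S)-5,9,13,17,21-pentamethyl-1-[(1R)-4-methylcyclohex-3-en-1-yl]docos-4-en-1-one
Conditions: Dess–Martin periodinane, CH2Cl2, 0 °C to rt
Reagents that add atoms: none
Why: Dess–Martin oxidation to the ketone under non-basic conditions should preserve the α-stereocentre and the Z olefin.

Step 14
Reactants: 23 (4Z,9S,13S,17S)-5,9,13,17,21-pentamethyl-1-[(1R)-4-methylcyclohex-3-en-1-yl]docos-4-en-1-one
Product: 24 (4R)-1-methyl-4-[(5Z,10S,14S,18S)-6,10,14,18,22-pentamethyltricosa-1,5-dien-2-yl]cyclohex-1-ene (CNP0141420.1)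
Conditions: Cp2TiMe2, toluene/THF, 70 °C, dark
Reagents that add atoms: dimethyltitanocene (Cp2TiMe2), C[Ti](C)(C1C=CC=C1)C1C=CC=C1
Why: Petasis methylenation (titanium methylidene, [2+2] addition and cycloreversion) is non-basic and should convert the enolisable α-branched ketone into the 1,1-disubstituted olefin without epimerising the ring stereocentre.

**Compound list**

1 | 3-[(benzyloxy)methyl]cyclobutan-1-one | O=C1CC(COCc2ccccc2)C1 | starting material
2 | isopropenylmagnesium bromide | C=C(C)[Mg]Br | starting material
3 | cis-3-[(benzyloxy)methyl]-1-(prop-1-en-2-yl)cyclobutan-1-ol | O[C@@]1(C(C)=C)C[C@@H](COCc2ccccc2)C1 | intermediate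
4 | (5R)-5-[(benzyloxy)methyl]-2-methylcyclohexan-1-one (C2 epimers) | c1ccccc1COC[C@H]1CC(=O)C(C)CC1 | intermediate
5 | (5R)-5-[(benzyloxy)methyl]-2-methylcyclohex-1-en-1-yl trifluoromethanesulfonate | c1ccccc1COC[C@H]1CC(OS(=O)(=O)C(F)(F)F)=C(C)CC1 | intermediate
6 | (R)-{[(4-methylcyclohex-3-en-1-yl)methoxy]methyl}benzene | c1ccccc1COC[C@H]1CC=C(C)CC1 | intermediate
7 | (R)-(4-methylcyclohex-3-en-1-yl)methanol | OC[C@H]1CC=C(C)CC1 | intermediate
8 | (R)-4-methylcyclohex-3-ene-1-carbaldehyde | O=C[C@H]1CC=C(C)CC1 | intermediate
9 | (5E,9E,13E)-6,10,14,18-tetramethylnonadeca-5,9,13,17-tetraen-2-one | CC(=O)CC/C=C(\C)CC/C=C(\C)CC/C=C(\C)CCC=C(C)C | starting material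
10 | (6S,10S,14S)-6,10,14,18-tetramethylnonadecan-2-one | CC(=O)CCC[C@@H](C)CCC[C@@H](C)CCC[C@@H](C)CCCC(C)C | intermediate
11 | (4S,8S,12S)-4,8,12,16-tetramethylheptadecyl acetate | CC(=O)OCCC[C@@H](C)CCC[C@@H](C)CCC[C@@H](C)CCCC(C)C | intermediate
12 | (4S,8S,12S)-4,8,12,16-tetramethylheptadecan-1-ol | OCCC[C@@H](C)CCC[C@@H](C)CCC[C@@H](C)CCCC(C)C | intermediate
13 | (4S,8S,12S)-1-bromo-4,8,12,16-tetramethylheptadecane | BrCCC[C@@H](C)CCC[C@@H](C)CCC[C@@H](C)CCCC(C)C | intermediate
14 | propyne | CC#C | starting material
15 | oxirane | C1CO1 | starting material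
16 | [(4S,8S,12S)-4,8,12,16-tetramethylheptadecyl]magnesium bromide | Br[Mg]CCC[C@@H](C)CCC[C@@H](C)CCC[C@@H](C)CCCC(C)C | intermediate
17 | [(4S,8S,12S)-4,8,12,16-tetramethylheptadecyl]copper | [Cu]CCC[C@@H](C)CCC[C@@H](C)CCC[C@@H](C)CCCC(C)C | intermediate
18 | [(1Z,6S,10S,14S)-2,6,10,14,18-pentamethylnonadec-1-en-1-yl]copper | [Cu]/C=C(/C)CCC[C@@H](C)CCC[C@@H](C)CCC[C@@H](C)CCCC(C)C | intermediate
19 | (3Z,8S,12S,16S)-4,8,12,16,20-pentamethylhenicos-3-en-1-ol | OCC/C=C(/C)CCC[C@@H](C)CCC[C@@H](C)CCC[C@@H](C)CCCC(C)C | intermediate
20 | (3Z,8S,12S,16S)-1-bromo-4,8,12,16,20-pentamethylhenicos-3-ene | BrCC/C=C(/C)CCC[C@@H](C)CCC[C@@H](C)CCC[C@@H](C)CCCC(C)C | intermediate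
21 | [(3Z,8S,12S,16S)-4,8,12,16,20-pentamethylhenicos-3-en-1-yl]magnesium bromide | Br[Mg]CC/C=C(/C)CCC[C@@H](C)CCC[C@@H](C)CCC[C@@H](C)CCCC(C)C | intermediate
22 | (4Z,9S,13S,17S)-5,9,13,17,21-pentamethyl-1-[(1R)-4-methylcyclohex-3-en-1-yl]docos-4-en-1-ol (carbinol epimers) | OC(CC/C=C(/C)CCC[C@@H](C)CCC[C@@H](C)CCC[C@@H](C)CCCC(C)C)[C@H]1CC=C(C)CC1 | intermediate
23 | (4Z,9S,13S,17S)-5,9,13,17,21-pentamethyl-1-[(1R)-4-methylcyclohex-3-en-1-yl]docos-4-en-1-one | O=C(CC/C=C(/C)CCC[C@@H](C)CCC[C@@H](C)CCC[C@@H](C)CCCC(C)C)[C@H]1CC=C(C)CC1 | intermediate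
24 | (4R)-1-methyl-4-[(5Z,10S,14S,18S)-6,10,14,18,22-pentamethyltricosa-1,5-dien-2-yl]cyclohex-1-ene | C=C(CC/C=C(/C)CCC[C@@H](C)CCC[C@@H](C)CCC[C@@H](C)CCCC(C)C)[C@H]1CC=C(C)CC1 | target

**Totals and risks**

Total step count: 14.
Longest linear sequence: 9 steps (steps 1–6, then 12–14); the chain branch is 8 steps (7–11, then 12–14).

Steps most likely to fail:

1. Step 2 (proposed new method). What may go wrong: β-hydride elimination and chain walking of the ring-opened alkylrhodium, or its protodemetalation, before the ring closes; or poor discrimination between the two enantiotopic ring bonds. Fallback (known chemistry), setting out from cyclobutanone 1 and returning at ketone 4: an enantioselective Baeyer–Villiger desymmetrisation of 1 (Baeyer–Villiger monooxygenase with O2 and cofactor recycling, or Sc(OTf)3 with a chiral N,N'-dioxide and mCPBA) should give (R)-4-[(benzyloxy)methyl]oxolan-2-one F1. Aminolysis with MeNH(OMe)·HCl and AlMe3 opens it to (S)-3-[(benzyloxy)methyl]-4-hydroxy-N-methoxy-N-methylbutanamide F2. I2, PPh3 and imidazole convert this into (R)-3-[(benzyloxy)methyl]-4-iodo-N-methoxy-N-methylbutanamide F3. Addition of Grignard reagent 2 at −78 °C gives (R)-5-[(benzyloxy)methyl]-6-iodo-2-methylhex-1-en-3-one F4. A 6-endo-trig radical cyclisation onto the enone terminus (Bu3SnH, AIBN, benzene, 80 °C, high dilution) then closes the same C5–C6 bond and delivers 4.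

2. Step 3. What may go wrong: loss of regiocontrol in the enolisation, with triflation toward the less substituted α-carbon, which would put the double bond on the wrong side of the former carbonyl carbon. Fallback, setting out from ketone 4 and returning at triflate 5: equilibrating silylation (TMSCl, NaI, Et3N, MeCN) gives the more substituted silyl enol ether (R)-{[5-((benzyloxy)methyl)-2-methylcyclohex-1-en-1-yl]oxy}trimethylsilane F5, which is purified from its regioisomer. MeLi in THF at 0 °C releases the regiodefined lithium (R)-5-[(benzyloxy)methyl]-2-methylcyclohex-1-en-1-olate F6, which is trapped with PhNTf2 to give 5.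

3. Step 7. What may go wrong: erosion of facial selectivity at one of the three remote olefins, or inhibition of the cationic iridium catalyst by the ketone leading to incomplete reduction. Fallback, setting out from ketone 9 and returning at ketone 10: the ketone is masked first (HC(OMe)3, MeOH, TsOH cat.) as (5E,9E,13E)-2,2-dimethoxy-6,10,14,18-tetramethylnonadeca-5,9,13,17-tetraene F7. This is hydrogenated with the same iridium catalyst to (6S,10S,14S)-2,2-dimethoxy-6,10,14,18-tetramethylnonadecane F8, and aqueous HCl in THF returns 10.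

**Further compounds**

F1 | step 2 | (R)-4-[(benzyloxy)methyl]oxolan-2-one | c1ccccc1COC[C@H]1CC(=O)OC1
F2 | step 2 | (S)-3-[(benzyloxy)methyl]-4-hydroxy-N-methoxy-N-methylbutanamide | c1ccccc1COC[C@H](CO)CC(=O)N(C)OC
F3 | step 2 | (R)-3-[(benzyloxy)methyl]-4-iodo-N-methoxy-N-methylbutanamide | c1ccccc1COC[C@H](CI)CC(=O)N(C)OC
F4 | step 2 | (R)-5-[(benzyloxy)methyl]-6-iodo-2-methylhex-1-en-3-one | c1ccccc1COC[C@H](CI)CC(=O)C(C)=C
F5 | step 3 | (R)-{[5-((benzyloxy)methyl)-2-methylcyclohex-1-en-1-yl]oxy}trimethylsilane | c1ccccc1COC[C@H]1CC(O[Si](C)(C)C)=C(C)CC1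
F6 | step 3 | lithium (R)-5-[(benzyloxy)methyl]-2-methylcyclohex-1-en-1-olate | c1ccccc1COC[C@H]1CC(O[Li])=C(C)CC1
F7 | step 7 | (5E,9E,13E)-2,2-dimethoxy-6,10,14,18-tetramethylnonadeca-5,9,13,17-tetraene | COC(C)(OC)CC/C=C(\C)CC/C=C(\C)CC/C=C(\C)CCC=C(C)C
F8 | step 7 | (6S,10S,14S)-2,2-dimethoxy-6,10,14,18-tetramethylnonadecane | COC(C)(OC)CCC[C@@H](C)CCC[C@@H](C)CCC[C@@H](C)CCCC(C)C
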